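Early in the elm run, at 0.833 min, the readings stand at 27% mono adduct and 5% double product, and the question is what becomes of the substrate that these two columns leave over.

| flask | substrate | partner | remark | time |
|---|---|---|---|---|
| ash | 13 mM | 20 mM (fed, over 1.2 min) | run made earlier |  |
| elm | 30 mM | 20 mM (fed, over 1.2 min) | run made earlier |  |
| larch | 20 mM | 10 mM (fed, over 1.2 min) | run made earlier |  |
| summer | 20 mM | 20.0 mM (fed, over 1.2 min) |  | 10 min |
| midnight | 20 mM | 20.0 mM (fed, over 2.5 min) |  | 10 min |
| autumn | 20 mM | 20.0 mM (fed, over 5.0 min) |  | 10 min |
| dusk | 20 mM | 20.0 mM (fed, over 10 min) |  | 10 min |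

| run | time / min | mono adduct / % | double product / % |
|---|---|---|---|
| ash | 0.833 | 39 | 8 |
| ash | 1.33 | 43 | 28 |
| ash | 2.00 | 40 | 43 |
| ash | 3.00 | 33 | 53 |
| ash | 4.00 | 32 | 58 |
| ash | 6.00 | 30 | 58 |
| ash | 10.0 | 29 | 62 |
| elm | 0.833 | 27 | 5 |
| elm | 1.33 | 38 | 10 |
| elm | 2.00 | 39 | 13 |
| elm | 3.00 | 40 | 12 |
| elm | 4.00 | 42 | 15 |
| elm | 6.00 | 43 | 12 |
| elm | 10.0 | 36 | 13 |
| larch | 2.00 | 34 | 9 |
| larch | 4.00 | 34 | 9 |
| larch | 6.00 | 35 | 7 |
| larch | 8.00 | 36 | 8 |
| larch | 10.0 | 36 | 8 |

(scatter of a reading: 1.5 percentage points)

- "hardly changes" means that all values lie within two and a half points (for a concentration: within two and a half percent of the largest)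

- share of mono adduct in all that became mono adduct or double product or side product for summer, midnight, autumn, dusk, in this order
- the course of these numbers from the first flask to the last (hardly changes / rises all the way / falls all the way / rises, then falls / falls, then rises)

*What do the readings not show?* Substrate and side product have no column, so the denominator of the asked share holds a term that was never read.

*What can be said of it?* Work with what is left. In the larch run at 10.0 min, mono adduct and double product leave 56.0% of the substrate charged. The partner bound, c_mono + 2 c_double, comes to 10.4 mM against 10 mM charged, so the partner is the limiting reagent there and its balance closes within the scatter.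

*Then is that remainder unreacted substrate?* The readings can't say. In the larch run, mono adduct and double product stay level from 2.00 min on, but these two columns hold no term for substrate lost to something unread.

The forecast gives 59%, 59%, 59.3% and 60.5%, with the course hardly changes. Its grounds begin: “Treating unaccounted substrate as unreacted”.

*What do the readings imply for summer?* Summer charges 20 mM substrate and 20.0 mM partner, so with a closed balance c_double, as a fraction of the substrate charged, equals what is left over. At 10.0 min, the elm run reads 13% double product at 0.667 partner per substrate, and the ash run reads 62% at 1.54. My straight line between these two readings gives 31.7% at the 1.00 of summer. This is the rest: the fraction of the substrate charged that stands in neither mono adduct nor double product.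

*And the weak spot?* The rest may be substrate or side product. Mono adduct is the charge less 2 times the rest, 36.5%. My own reckoning therefore commits to a range for summer: 53.5% if the rest stays substrate, down to 36.5% if it has turned wholly into side product. The forecast's 59% stands above this range.

The flasks give 48.6%, 47.9%, 46.4% and 46.4%, with the course hardly changes.

    substrate + partner → mono adduct + by-product (k = 3.12 L mol⁻¹ s⁻¹)
    partner + mono adduct → double product + by-product (k = 2.11 L mol⁻¹ s⁻¹)
    substrate + by-product → side product (k = 0.0861 L mol⁻¹ s⁻¹)
    partner → decomposed reagent (k = 5.61 × 10⁻⁴ s⁻¹)

Summer has a rest of 29.2% at 10.0 min, beside the 31.7% carried, and it stands as substrate 12.1% plus side product 17.2%: by-product from the two main steps takes up substrate. That step is still running at the asked time, for summer reads 42.7% at 100 min, which is 5.9 percentage points lower. Dusk, with partner 5.59% still left, has a rest of 34.3%, above the 31.7% carried, standing as substrate 17.8% plus side product 16.6%, so its share lies between 38.2% and 58.1% and reads 46.4%.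

The readings are calculated for an exercise, noise included.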